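A flask of this racemate cannot hold more left-handed product than the half of its charge that was left-handed, and the spring run already stands at that ceiling at 2.08 d, with 49.7% left-handed product and 0% left-handed substrate.

common to all: gas 200 mM (held)

| flask | left-handed substrate | right-handed substrate | catalyst | temperature | remark | time |
|---|---|---|---|---|---|---|
| spring | 2 M | 2 M | 1.5 mol% | 40 °C | run made earlier |  |
| midnight | 2 M | 2 M | 3.4 mol% | 73 °C | run made earlier |  |
| alpha | 2.0 M | 2.0 M | 2.3 mol% |  | at 85 °C until 30 h, from then on at 25 °C | 2.5 d |
| zeta | 2.0 M | 2.0 M | 2.3 mol% | 85 °C |  | 2.5 d |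
| gamma | 2.0 M | 2.0 M | 2.3 mol% | 25 °C |  | 2.5 d |
| epsilon | 2.0 M | 2.0 M | 2.3 mol% | 55 °C |  | 2.5 d |

| run | time / d | left-handed product / % | right-handed product / % | left-handed substrate / % |
|---|---|---|---|---|
| spring | 2.08 | 49.7 | 12.3 | 0 |
| spring | 5.00 | 50.2 | 28.5 | 0.4 |
| spring | 10.0 | 49.7 | 41.8 | 0 |
| spring | 25.0 | 49.6 | 49.7 | 0 |
| midnight | 1.04 | 49.9 | 26.5 | 0.5 |
| midnight | 2.50 | 50.1 | 48.9 | 0 |
| midnight | 4.00 | 50.1 | 49.2 | 0.2 |
| midnight | 5.00 | 49.6 | 49.7 | 0.3 |

(standard deviation of a reading: 0.3 percentage points)

* which flask leads in excess of left-handed product over right-handed product ("all alike" within 1.5 percentage points) (alpha / zeta / gamma / epsilon / all alike)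
* excess of left-handed product over right-handed product at the end, alpha
* excess of left-handed product over right-handed product at the end, zeta
* excess of left-handed product over right-handed product at the end, gamma
* excess of left-handed product over right-handed product at the end, epsilon

- catalyst is single-handed; left-handed substrate and right-handed substrate are mirror images of each other, charged as a racemate, each of them at the stated concentration
- the earlier runs were read with a standard deviation of 0.3 percentage points
- at the start none of the gas is in solution
- an excess is the difference of the two amounts in percent of their sum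
- an excess is below zero if the other one leads

Build gamma one process at a time. With the left-handed step alone, left-handed product reaches the ceiling, nothing else forms, and the excess is 100%. Now add the slow step. If f is the fraction of right-handed substrate still present, and left-handed product stands at the ceiling, the excess is f divided by (two minus f), and time has dropped out of the rule.

The pace of f comes from the spring run, taking right-handed substrate as the ceiling minus right-handed product. Its two stretches read 0.192 d⁻¹ and 0.193 d⁻¹, so the decay looks pseudo-first-order, with 0.193 d⁻¹ overall. Taken as proportional to catalyst, this gives the right-handed pace at 2.3 mol% and 40 °C, 0.295 d⁻¹. Running from the start at that temperature for 2.5 d, it takes a charge like gamma's to an excess of 31.4%.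

Next comes the gas, which starts out of solution. Run backwards, the spring decay reaches the full right-handed charge at 0.614 d, and the midnight run reads 2.10 d⁻¹ and a delay of 0.680 d. Holding the spring delay raises the excess to 40.1%.

Last comes temperature. Per unit of catalyst, the pace grows 4.80 times from 40 °C to 73 °C, a rough reading since the midnight value rests on a shortfall of 1.1 percentage points. Spreading that factor evenly over the degrees gives gamma 0.145 d⁻¹ and an excess of 61.4%. The same reckoning gives epsilon 19.1%, zeta 0.442%, and alpha, hot until 30 h, 9.24%, so gamma leads.

The forecast, reading “the left-handed substrate taking the gas first”, also names gamma, with its own figures of 14.8% for alpha, 0.7% for zeta, 65.5% for gamma and 19% for epsilon.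

The flasks give 17.7% for alpha, 1.50% for zeta, 71.6% for gamma and 16.3% for epsilon, and gamma leads.

    coupling partner + catalyst + left-handed substrate → catalyst + left-handed product (k = 1.20 L² mol⁻² min⁻¹, Ea = 60.0 kJ mol⁻¹)
    coupling partner + catalyst + right-handed substrate → catalyst + right-handed product (k = 0.00760 L² mol⁻² min⁻¹, Ea = 67.0 kJ mol⁻¹)
    gas ⇌ coupling partner, rate k3*(csat - [coupling partner]) (kL = 0.0140 min⁻¹)
    coupling partner → decomposition product (k = 1.40 × 10⁻⁵ min⁻¹, Ea = 103 kJ mol⁻¹)
    2 coupling partner → self-condensation product (k = 0.00170 L mol⁻¹ min⁻¹, Ea = 79.0 kJ mol⁻¹)
    (constants at 25 °C)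

The neighbouring flask is gamma repeated at 40 °C, the spring temperature, so the temperature step drops out and 0.295 d⁻¹, the spring pace scaled to 2.3 mol%, applies unchanged. With the delay of 0.614 d, the reckoning leaves 57.3% of the charged right-handed substrate and an excess of 40.1%. That flask ends with 58% of its charged right-handed substrate, 50.0% left-handed product and 21.2% right-handed product, an excess of 40.5%.

The readings stem from a simulated flask with constants of no real substance; noise was put on by code.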